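**Strategy**

Everything rests on opening ring C at C9–C11 together with the lactone bond C10–O. In the key step a bromomethyl ketone on C13 of a spiro-linked ring D gives an α-keto radical at C11 that adds to C9 of a C9=C10 alkene in ring B; the tertiary C10 radical is oxidised and captured by the C19 ester. One operation closes ring C (the bicyclo[3.2.1]octane), forms the 19,10-lactone and sets C9 and C10. It exploits the cis arrangement of C11 and the lactone oxygen across C9–C10 and the C12 oxygen next to C11. The precursor is a spiro[4.4]nonane-fused hydrindene keto acid that carries rings A, B and D but no ring C.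

Key step: step 19

Remark: atom numbers and α/β labels follow gibberellane numbering and the usual drawing of the target (β is the face of H-5 and H-9).
Remark: C10 is a temporary stereocentre (set in step 3, erased in step 13) that relays the absolute configuration to C5; C6 is carried as either epimer in 11–14 and is equilibrated in step 9.
Remark: the cupreine catalyst of step 3 is assigned by analogy with indanone β-keto esters; its pseudo-enantiomer (the cupreidine ether) would give the antipode.

**Route**

Step 1
Reactants: 1 dimethyl succinate; 2 allyl acrylate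
Product: 4 3-allyl 1-methyl 4-oxocyclopentane-1,3-dicarboxylate (ring B; mixture of enolisable diastereomers), via Michael adduct triester 3 (not isolated)
Conditions: LDA, THF, −78 °C; add 2; −78 °C → rt; aq. NH4Cl
Reagents that add atoms: none
Why: Tandem Michael addition–Dieckmann condensation, in which the succinate enolate adds to the acrylate and the new ester enolate closes the five-membered ring on the distal succinate ester; both stereocentres are enolisable and are erased or reset later.

Step 2
Reactants: 4 3-allyl 1-methyl 4-oxocyclopentane-1,3-dicarboxylate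
Product: 6 1-allyl 3-methyl 5-oxocyclopent-1-ene-1,3-dicarboxylate, via selenide 5 (not isolated)
Conditions: PhSeCl, pyridine, CH2Cl2, 0 °C; then 30% H2O2, 0 °C; used at once
Reagents that add atoms: none
Why: α-Selenenylation of the β-keto ester and selenoxide syn-elimination give the 2-alkoxycarbonyl enone, whose acidic γ-hydrogen at C6 makes it a vinylogous β-keto ester pronucleophile.

Step 3
Reactants: 6 1-allyl 3-methyl 5-oxocyclopent-1-ene-1,3-dicarboxylate; 7 acrolein
Product: 8 1-allyl 3-methyl (1R)-5-oxo-1-(3-oxopropyl)cyclopent-2-ene-1,3-dicarboxylate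
Conditions: 9-O-(9-phenanthryl)cupreine (10 mol %), CH2Cl2, −24 °C
Reagents that add atoms: none
Why: Cinchona-alkaloid-catalysed asymmetric Michael addition, in which the bifunctional catalyst forms the dienolate of 6 and directs its doubly activated α-carbon (C10) onto hydrogen-bonded acrolein, so that the catalyst sets the quaternary C10 centre and the ring double bond moves to C5=C6.

Step 4
Reactants: 8 the aldehyde of step 3; 9 tert-butyl diazoacetate
Product: 10 1-allyl 3-methyl (1R)-1-(5-tert-butoxy-3,5-dioxopentyl)-5-oxocyclopent-2-ene-1,3-dicarboxylate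
Conditions: SnCl2 (10 mol %), CH2Cl2, rt
Reagents that add atoms: none
Why: Roskamp reaction, in which the diazo ester adds to the aldehyde and a 1,2-hydride shift with loss of N2 gives the β-keto ester, the hindered ketone and the enoate being inert.

Step 5
Reactants: 10 the β-keto ester of step 4
Product: 12 cis-fused A/B triester (3,9-dioxo; 4β-methyl; 4α-CO2t-Bu; 5β-H; 6-CO2Me; 10β-CO2allyl), via bicyclic keto ester 11 (not isolated)
Conditions: Cs2CO3, MeCN, rt → 40 °C; then MeI, 0 °C → rt
Reagents that add atoms: iodomethane, CI
Why: Intramolecular 6-exo Michael addition of the β-keto ester to the C5=C6 enoate (the C8=C6 isomer equilibrates through the dienolate and cannot cyclise) closes ring A cis to the C10–C1 tether, which fixes C5 (H β), and the resulting enolate is C-methylated on the convex β face, anti to the axial C9–C10 bond of the cis-hydrindane, placing the methyl β and the ester α at C4.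

Step 6
Reactants: 12 cis-fused A/B triester
Product: 13 3β-alcohol of 12
Conditions: (R)-2-methyl-CBS-oxazaborolidine (20 mol %), catecholborane, toluene, −78 °C
Reagents that add atoms: none
Why: Corey–Bakshi–Shibata reduction, in which the six-membered C3 ketone should react before the intrinsically less reactive cyclopentanone at C9 (which is also shielded by the fully substituted C10 on the concave face) and the (R)-catalyst, with quaternary C4 as the large group, delivers hydride to the α face to give the 3β-alcohol.

Step 7
Reactants: 13 3β-alcohol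
Product: 14 3β-triethylsilyl ether of 13
Conditions: TESOTf, 2,6-lutidine, CH2Cl2, −78 °C
Reagents that add atoms: triethylsilyl triflate, CC[Si](CC)(CC)OS(=O)(=O)C(F)(F)F
Why: Silylation of the hindered secondary alcohol; at −78 °C with lutidine the C9 ketone is not converted into an enol silane.

Step 8
Reactants: 15 1,4-dibromo-2,3-bis(bromomethyl)but-2-ene
Product: 16 2,3-bis(bromomethyl)buta-1,3-diene
Conditions: Zn–Cu couple (1 equiv), Et2O/DMF, 0 °C → rt
Reagents that add atoms: none
Why: Zinc-mediated 1,4-reductive debromination of the tetrabromide gives the bis-allylic dibromodiene, which is used directly.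

Step 9
Reactants: 14 3β-triethylsilyl ether; 16 2,3-bis(bromomethyl)buta-1,3-diene
Product: 17 spiro diene (ring D = 3,4-dimethylenecyclopentane spiro at C8; 6β-CO2Me; 10β-CO2allyl)
Conditions: KHMDS (1.1 equiv), THF, −78 °C, then 16; then KOtBu (2 equiv), THF/t-BuOH, 0 °C → rt
Reagents that add atoms: none
Why: Double enolate C-alkylation (spiroannulation), in which the blocked C10 forces enolisation at C8 and the second, 5-exo-tet alkylation closes a symmetric ring D that leaves C8 non-stereogenic; the excess alkoxide, too hindered to add to the C9 ketone, equilibrates C6 to the more stable epimer with the ester on the β face, anti to C4.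

Step 10
Reactants: 17 spiro diene
Product: 18 cis-fused C9 ketone with 10β-H (C10 ester removed)
Conditions: Pd(PPh3)4 (5 mol %), morpholine, THF, rt
Reagents that add atoms: none
Why: Tsuji–Trost-type deallylation, in which zerovalent palladium ionises the allyl ester, morpholine takes the allyl group and the β-keto acid loses CO2; protonation from the convex face gives the cis-fused ketone, whose C10 centre is erased in step 13.

Step 11
Reactants: 18 cis-fused C9 ketone
Product: 19 7-oic acid of 18
Conditions: LiOH, THF/MeOH/H2O, 45 °C; then aq. HCl to pH 4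
Reagents that add atoms: lithium hydroxide, [Li+].[OH-]
Why: Saponification of the methyl ester frees the C7 acid, the tert-butyl ester being inert to hydroxide.

Step 12
Reactants: 19 7-oic acid
Product: 20 iodolactone (7→16 δ-lactone; 16-iodomethyl; 13-methylene)
Conditions: I2, NaHCO3, MeCN/H2O, 0 °C, dark
Reagents that add atoms: iodine, II
Why: Iodolactonisation, in which the 6β-carboxylate can reach only the diene carbon joined to the β-methylene of ring D through a cis-fused six-membered ring, so oxygen adds to C16 and iodine to the terminal C17; this desymmetrises ring D, fixes C8 and C16, and masks both the C16 methylene and the acid.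

Step 13
Reactants: 20 iodolactone
Product: 21 C9 enol triflate (C9=C10) of 20
Conditions: KHMDS, THF, −78 °C; then PhNTf2, −78 → 0 °C
Reagents that add atoms: N-phenylbis(trifluoromethanesulfonimide), O=S(=O)(N(c1ccccc1)S(=O)(=O)C(F)(F)F)C(F)(F)F
Why: Deprotonation of the ketone at its only α-hydrogen (C10) and O-triflation give the enol triflate, which removes the competing ketone and fixes the position of the later alkene.

Step 14
Reactants: 21 enol triflate
Product: 22 13-ketone of 21
Conditions: OsO4 (2 mol %), NaIO4, 2,6-lutidine, dioxane/H2O, rt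
Reagents that add atoms: sodium periodate, [Na+].[O-]I(=O)(=O)=O
Why: Lemieux–Johnson oxidation cleaves the electron-rich 1,1-disubstituted alkene to the C13 ketone, the enol triflate alkene being electron-poor and inert.

Step 15
Reactants: 22 13-ketone; 23 ethyl vinyl ether
Product: 24 13-(1-ethoxyvinyl)-13-hydroxy iodolactone
Conditions: 23, t-BuLi, THF, −78 → 0 °C; CeCl3, −78 °C; then 22, −78 °C; aq. NH4Cl
Reagents that add atoms: none
Why: The organocerium acyl-anion equivalent adds to the only ketone from the exo face of the 2-oxabicyclo[3.2.1]octane, anti to the lactone bridge, which puts C12 on the C9 side and the hydroxyl on the C6 side, the configuration required at C13.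

Step 16
Reactants: 24 13-(1-ethoxyvinyl)-13-hydroxy iodolactone
Product: 25 ring-opened 7-oic acid with 16-methylene
Conditions: SmI2, HMPA, THF, −20 °C; pH 7 buffer
Reagents that add atoms: none
Why: Reductive β-elimination, in which divalent samarium reduces the primary iodide and the organosamarium expels the carboxylate, regenerating the C16 methylene and the C7 acid and freeing ring D for the later bridging.

Step 17
Reactants: 25 ring-opened acid
Product: 26 C9=C10 alkene of 25
Conditions: Pd(OAc)2 (5 mol %), PPh3, HCO2H (2 equiv), Bu3N (4 equiv), DMF, 60 °C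
Reagents that add atoms: none
Why: Palladium-catalysed formate reduction of the enol triflate gives the trisubstituted C9=C10 alkene regiospecifically, the excess amine keeping the medium basic so that the enol ether survives.

Step 18
Reactants: 26 C9=C10 alkene
Product: 27 bromomethyl ketone (13-hydroxy-13-bromoacetyl)
Conditions: NBS (1.0 equiv), NaHCO3, THF/H2O, −20 °C
Reagents that add atoms: N-bromosuccinimide, O=C1CCC(=O)N1Br; water, O
Why: Bromination of the enol ether, by far the most nucleophilic alkene, and hydrolysis of the bromo-oxocarbenium ion give the bromomethyl ketone.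

Step 19
Reactants: 27 bromomethyl ketone
Product: 28 12-oxo-3-O-triethylsilyl derivative of the target (ring C and 19,10-lactone closed)
Conditions: fac-Ir(ppy)3 (1 mol %), 2,6-lutidine, MeCN (0.02 M), blue LEDs, rt
Reagents that add atoms: none
Why: Radical–polar crossover carbolactonisation: the excited trivalent iridium complex reduces the C–Br bond, the electrophilic α-keto radical at C11 adds 6-exo-trig to the less substituted end (C9) of the electron-rich C9=C10 alkene, tetravalent iridium oxidises the tertiary C10 radical to the cation, and the C19 tert-butyl ester carbonyl captures it with loss of isobutene. The closest known reactions are photoredox atom-transfer radical additions of α-bromo carbonyl compounds to alkenoic acids that end in γ-lactones, and 6-exo cyclisations of α-keto radicals. Ring C closes in the 6-exo mode and the lactone in the 5-exo mode onto the cation. C9 is set by the tether, since C14 lies on the α face of ring B and C12 on the C9 side of ring D (steps 12 and 15), so C11 can reach only the α face (H-9 β); C10 is set by C4, whose α-carboxyl can reach only the α face of the planar cation. The step needs selectivity for C9=C10 over the C16 methylene (4-exo and 5-endo closures are disfavoured) and over 1,5-hydrogen transfer, and capture of the cation before elimination; the free C7 acid should be a poorer competitor because it would have to close a more strained 2-oxabicyclo[2.2.1]heptanone across ring B.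

Step 20
Reactants: 28 12-oxo-3-O-triethylsilyl derivative
Product: 30 the target 3β,12α,13-trihydroxy-20-norgibberell-16-ene-7,19-dioic acid 19,10-lactone (CNP0260503.1), via silyl ether 29 (not isolated)
Conditions: L-Selectride (LiBH(s-Bu)3), THF, −78 °C; then AcOH/THF/H2O (3:1:1), 40 °C
Reagents that add atoms: none
Why: The bulky hydride should attack the C12 ketone from the β face, away from the axial C9–C10 bond that shields the α face of the chair-like ring C (equatorial attack on a 3-axially substituted cyclohexanone), giving the axial 12α-alcohol, and mild acid then removes the triethylsilyl group.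

**Compound list**

1 | dimethyl succinate | COC(=O)CCC(=O)OC | starting material
2 | allyl acrylate | C=CC(=O)OCC=C | starting material
3 | 4-allyl 1,2-dimethyl butane-1,2,4-tricarboxylate (racemic Michael adduct) | COC(=O)CC(CCC(=O)OCC=C)C(=O)OC | intermediate
4 | 3-allyl 1-methyl 4-oxocyclopentane-1,3-dicarboxylate (mixture of enolisable diastereomers) | COC(=O)C1CC(=O)C(C(=O)OCC=C)C1 | intermediate
5 | 3-allyl 1-methyl 4-oxo-3-(phenylselanyl)cyclopentane-1,3-dicarboxylate | COC(=O)C1CC(=O)C([Se]c2ccccc2)(C(=O)OCC=C)C1 | intermediate
6 | 1-allyl 3-methyl 5-oxocyclopent-1-ene-1,3-dicarboxylate (racemic, C3 enolisable) | COC(=O)C1CC(=O)C(C(=O)OCC=C)=C1 | intermediate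
7 | acrolein | C=CC=O | starting material
8 | 1-allyl 3-methyl (1R)-5-oxo-1-(3-oxopropyl)cyclopent-2-ene-1,3-dicarboxylate | O=CCC[C@]1(C(=O)OCC=C)C(=O)CC(C(=O)OC)=C1 | intermediate
9 | tert-butyl diazoacetate | CC(C)(C)OC(=O)C=[N+]=[N-] | starting material
10 | 1-allyl 3-methyl (1R)-1-(5-tert-butoxy-3,5-dioxopentyl)-5-oxocyclopent-2-ene-1,3-dicarboxylate | CC(C)(C)OC(=O)CC(=O)CC[C@]1(C(=O)OCC=C)C(=O)CC(C(=O)OC)=C1 | intermediate
11 | cis-fused A/B keto ester (3,9-dioxo; 4-CO2t-Bu, enolisable; 5β-H; 6-CO2Me, either epimer; 10β-CO2allyl) | COC(=O)C1CC(=O)[C@@]2(C(=O)OCC=C)CCC(=O)C(C(=O)OC(C)(C)C)[C@@H]12 | intermediate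
12 | cis-fused A/B triester (3,9-dioxo; 4β-methyl; 4α-CO2t-Bu; 5β-H; 6-CO2Me, either epimer; 10β-CO2allyl) | COC(=O)C1CC(=O)[C@@]2(C(=O)OCC=C)CCC(=O)[C@@](C)(C(=O)OC(C)(C)C)[C@@H]12 | intermediate
13 | 3β-alcohol of 12 | COC(=O)C1CC(=O)[C@@]2(C(=O)OCC=C)CC[C@H](O)[C@@](C)(C(=O)OC(C)(C)C)[C@@H]12 | intermediate
14 | 3β-triethylsilyl ether of 13 | COC(=O)C1CC(=O)[C@@]2(C(=O)OCC=C)CC[C@H](O[Si](CC)(CC)CC)[C@@](C)(C(=O)OC(C)(C)C)[C@@H]12 | intermediate
15 | 1,4-dibromo-2,3-bis(bromomethyl)but-2-ene | BrCC(CBr)=C(CBr)CBr | starting material
16 | 2,3-bis(bromomethyl)buta-1,3-diene | BrCC(=C)C(=C)CBr | intermediate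
17 | spiro diene (ring D = 3,4-dimethylenecyclopentane spiro at C8; 6β-CO2Me; 10β-CO2allyl; 3β-OTES) | COC(=O)[C@@H]1C2(CC(=C)C(=C)C2)C(=O)[C@@]3(C(=O)OCC=C)CC[C@H](O[Si](CC)(CC)CC)[C@@](C)(C(=O)OC(C)(C)C)[C@@H]13 | intermediate
18 | cis-fused C9 ketone, 10β-H (C10 ester removed) | COC(=O)[C@@H]1C2(CC(=C)C(=C)C2)C(=O)[C@H]3CC[C@H](O[Si](CC)(CC)CC)[C@@](C)(C(=O)OC(C)(C)C)[C@@H]13 | intermediate
19 | 7-oic acid of 18 | OC(=O)[C@@H]1C2(CC(=C)C(=C)C2)C(=O)[C@H]3CC[C@H](O[Si](CC)(CC)CC)[C@@](C)(C(=O)OC(C)(C)C)[C@@H]13 | intermediate
20 | iodolactone (7→16 δ-lactone; 16-iodomethyl; 13-methylene; 9-oxo) | O=C1O[C@]2(CI)C[C@]3(CC2=C)C(=O)[C@H]4CC[C@H](O[Si](CC)(CC)CC)[C@@](C)(C(=O)OC(C)(C)C)[C@H]4[C@H]13 | intermediate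
21 | C9 enol triflate (C9=C10) of 20 | O=C1O[C@]2(CI)C[C@]3(CC2=C)C(OS(=O)(=O)C(F)(F)F)=C4CC[C@H](O[Si](CC)(CC)CC)[C@@](C)(C(=O)OC(C)(C)C)[C@H]4[C@H]13 | intermediate
22 | 13-ketone of 21 | O=C1O[C@]2(CI)C[C@]3(CC2=O)C(OS(=O)(=O)C(F)(F)F)=C4CC[C@H](O[Si](CC)(CC)CC)[C@@](C)(C(=O)OC(C)(C)C)[C@H]4[C@H]13 | intermediate
23 | ethyl vinyl ether | C=COCC | starting material
24 | 13-(1-ethoxyvinyl)-13-hydroxy iodolactone (C12 on the C9 side, OH on the C6 side) | O=C1O[C@]2(CI)C[C@]3(C[C@@]2(O)C(=C)OCC)C(OS(=O)(=O)C(F)(F)F)=C4CC[C@H](O[Si](CC)(CC)CC)[C@@](C)(C(=O)OC(C)(C)C)[C@H]4[C@H]13 | intermediate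
25 | ring-opened acid (7-oic acid; 16-methylene; 13-hydroxy-13-(1-ethoxyvinyl); C9 enol triflate) | OC(=O)[C@@H]1[C@]2(CC(=C)[C@](O)(C(=C)OCC)C2)C(OS(=O)(=O)C(F)(F)F)=C3CC[C@H](O[Si](CC)(CC)CC)[C@@](C)(C(=O)OC(C)(C)C)[C@@H]13 | intermediate
26 | C9=C10 alkene of 25 | OC(=O)[C@@H]1[C@]2(CC(=C)[C@](O)(C(=C)OCC)C2)C=C3CC[C@H](O[Si](CC)(CC)CC)[C@@](C)(C(=O)OC(C)(C)C)[C@@H]13 | intermediate
27 | bromomethyl ketone (13-hydroxy-13-bromoacetyl; key-step precursor) | OC(=O)[C@@H]1[C@]2(CC(=C)[C@](O)(C(=O)CBr)C2)C=C3CC[C@H](O[Si](CC)(CC)CC)[C@@](C)(C(=O)OC(C)(C)C)[C@@H]13 | intermediate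
28 | 12-oxo-3-O-triethylsilyl derivative of the target | C=C1C[C@]23C[C@@]1(O)C(=O)C[C@H]2[C@@]12CC[C@H](O[Si](CC)(CC)CC)[C@@](C)(C(=O)O1)[C@H]2[C@@H]3C(=O)O | intermediate
29 | 3-O-triethylsilyl ether of the target | C=C1C[C@]23C[C@@]1(O)[C@@H](O)C[C@H]2[C@@]12CC[C@H](O[Si](CC)(CC)CC)[C@@](C)(C(=O)O1)[C@H]2[C@@H]3C(=O)O | intermediate
30 | 3β,12α,13-trihydroxy-20-norgibberell-16-ene-7,19-dioic acid 19,10-lactone (CNP0260503.1) | C=C1C[C@]23C[C@@]1(O)[C@@H](O)C[C@H]2[C@@]12CC[C@H](O)[C@@](C)(C(=O)O1)[C@H]2[C@@H]3C(=O)O | target

**Step count and risks**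

Total: 20 steps. Longest linear sequence: 19 steps (steps 1–7 and 9–20).

Step 19 (key step). The radical may be reduced before it cyclises, may abstract an allylic hydrogen from C15, or the C10 cation may eliminate or be captured on the β face by the C7 acid. The fallback sets out from 27 and comes back at 28. Diazo transfer with N,N′-ditosylhydrazine and DBU converts 27 into the diazoketone F1. After silylation of the acid and the alcohol in the flask (BSA), intramolecular cyclopropanation of the C9=C10 alkene with Cu(acac)2 in toluene gives the cyclopropyl ketone F2, with C11 bonded to C9 and C10 on the α face. BF3·OEt2 in CH2Cl2 at low temperature then opens the activated cyclopropane at the tertiary C10 through the free cation, and the 19-ester captures it on the α face with loss of isobutene to give 28.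

Step 3. The dienolate may react at the γ-carbon (C6) instead of C10, the unstable enone may oligomerise, or facial control may be poor on this unusual pronucleophile. The fallback sets out from 4 and comes back at 12. The saturated keto ester 4, the substrate class for which this catalysis is established, is added to acrolein with the same catalyst to give the aldehyde F3 (C6 epimers). Trimethyl orthoformate and PPTS give the dimethyl acetal F4. LiHMDS and PhSeBr selenenylate the ketone at C8 to give the selenide F5, and H2O2 eliminates it towards C6 to the enone acetal F6. PPTS in wet acetone frees the enone aldehyde F7, and the Roskamp reaction with 9 gives the keto ester F8. F8 is the alkene isomer of 10 and, through the common dienolate, enters step 5 to give 12.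

Step 20. Hydride may be delivered to the α face of the C12 ketone and give the equatorial 12β-alcohol. The fallback sets out from 28 and comes back at 29: the substrate-controlled hydride is replaced by a reagent-controlled reduction with (R)-2-methyl-CBS-oxazaborolidine and catecholborane (quaternary C13 as the large group, which by the same model as in step 6 corresponds to the 12S alcohol). Catecholborane is chosen so that the C16 methylene is not hydroborated. No new compound is formed.

**Further compounds**

F1 | step 19 | diazoketone from 27 (13-hydroxy-13-diazoacetyl) | OC(=O)[C@@H]1[C@]2(CC(=C)[C@](O)(C(=O)C=[N+]=[N-])C2)C=C3CC[C@H](O[Si](CC)(CC)CC)[C@@](C)(C(=O)OC(C)(C)C)[C@@H]13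
F2 | step 19 | cyclopropyl ketone (C9–C10–C11 cyclopropane on the α face; 12-oxo; 19-tert-butyl ester) | C=C1C[C@]23C[C@@]1(O)C(=O)[C@@H]4[C@H]2[C@@]45CC[C@H](O[Si](CC)(CC)CC)[C@@](C)(C(=O)OC(C)(C)C)[C@H]5[C@@H]3C(=O)O
F3 | step 3 | 3-allyl 1-methyl 4-oxo-3-(3-oxopropyl)cyclopentane-1,3-dicarboxylate (C10 set, C6 epimers) | O=CCC[C@]1(C(=O)OCC=C)C(=O)CC(C(=O)OC)C1
F4 | step 3 | dimethyl acetal of F3 | COC(OC)CC[C@]1(C(=O)OCC=C)C(=O)CC(C(=O)OC)C1
F5 | step 3 | C8 phenylselenide of F4 | COC(OC)CC[C@]1(C(=O)OCC=C)C(=O)C([Se]c2ccccc2)C(C(=O)OC)C1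
F6 | step 3 | enone acetal (C8=C6) | COC(OC)CC[C@]1(C(=O)OCC=C)C(=O)C=C(C(=O)OC)C1
F7 | step 3 | enone aldehyde (C8=C6 isomer of 8) | O=CCC[C@]1(C(=O)OCC=C)C(=O)C=C(C(=O)OC)C1
F8 | step 3 | enone β-keto ester (C8=C6 isomer of 10) | CC(C)(C)OC(=O)CC(=O)CC[C@]1(C(=O)OCC=C)C(=O)C=C(C(=O)OC)C1
F0 | step 20 | none | none
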